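The route moves one peroxide oxygen. The 1,2-dioxane (Oa, Ob, C3, C4, C5, C6) is derived from a 1,2-dioxolane (Oa, Ob, C4, C5, C6) that bears C3 outside the ring. The key step exploits the vicinal C3–Ob/C4–O(lactone) pair at the dioxane/γ-lactone fusion. Triflation of a C3 carbinol lets Ob slide from C4 to C3 through a peroxonium ion while the C1 ester closes on C4, so dioxane and lactone form together with inversion at both carbons. The precursor, a β-hydroxy ester on a 3-alkoxy-1,2-dioxolane, comes from m-xylene by Birch reduction, Shi epoxidation and ozonolysis. C6 follows by axial allylation of the bicyclic peroxycarbenium ion.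

Key step: step 5

Remark: target numbering is C1 (lactone C=O), C2 (CH2), C3 (CH–OO), C4 (C(CH3)–O-lactone), C5 (CH2), C6 (C(CH3)(C16H33)), with Oa on C6 and Ob on C3. Compounds 4–9 are assumed to be carried as mixtures of epimers at the ketal carbon C6, which is erased in step 6, so C6 is left undefined in their SMILES.

Step 1
Reactants: 1 m-xylene
Product: 2 1,5-dimethylcyclohexa-1,4-diene
Conditions: Li, NH3(l), EtOH, Et2O, −78 to −33 °C
Reagents that add atoms: none
Why: Birch reduction: the arene radical anion is protonated at C2 and C5, so both donor methyl groups stay on the two skipped double bonds and each olefin is locked by the ring as the Z-trisubstituted unit C2–C3H=C4(CH3)–C5 needed later; no stereocentre is formed.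

Step 2
Reactants: 2 1,5-dimethylcyclohexa-1,4-diene
Product: 3 (1S,6R)-1,3-dimethyl-7-oxabicyclo[4.1.0]hept-3-ene
Conditions: D-fructose-derived Shi ketone (30 mol %), Oxone (0.7 equiv), K2CO3, Bu4NHSO4, MeCN/DMM/aq. Na2B4O7–EDTA buffer, 0 °C
Reagents that add atoms: Oxone (potassium peroxymonosulfate), [K+].[O-]S(=O)(=O)OO
Why: Shi asymmetric epoxidation (chiral dioxirane, spiro transition state, trisubstituted olefins as the privileged class): the two olefins of 2 are equivalent and their faces enantiotopic, so one catalyst-controlled oxygen transfer sets C3 (R) and C4 (S) together, the D-fructose-derived ketone is expected to give this sense as it does for 1-substituted cyclohexenes, and substoichiometric oxidant limits bis-epoxidation.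

Step 3
Reactants: 3 (1S,6R)-1,3-dimethyl-7-oxabicyclo[4.1.0]hept-3-ene
Product: 5 (3R)-3-[(3R)-3,5-dimethyl-5-(2,2,2-trifluoroethoxy)-1,2-dioxolan-3-yl]-3-hydroxypropanal, via hydroperoxy ketal aldehyde 4 (not isolated)
Conditions: O3 (1 equiv), CH2Cl2/CF3CH2OH 4:1, −78 °C, N2 purge, no reductant; then PPTS (10 mol %), CH2Cl2, 0 °C
Reagents that add atoms: ozone, [O-][O+]=O; 2,2,2-trifluoroethanol, OCC(F)(F)F
Why: Criegee ozonolysis in a participating alcohol followed by acid-catalysed 5-exo-tet epoxide opening: the primary ozonide of the trisubstituted olefin should cleave to the more substituted carbonyl oxide at C6, CF3CH2OH traps it as 4 (chosen over MeOH because its ketal oxygen is too electron-poor to interfere in step 5), and the OOH group attacks the tertiary epoxide carbon C4 with inversion while the C3–O bond is kept.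

Step 4
Reactants: 5 (3R)-3-[(3R)-3,5-dimethyl-5-(2,2,2-trifluoroethoxy)-1,2-dioxolan-3-yl]-3-hydroxypropanal
Product: 6 methyl (3R)-3-[(3R)-3,5-dimethyl-5-(2,2,2-trifluoroethoxy)-1,2-dioxolan-3-yl]-3-hydroxypropanoate
Conditions: Br2, NaHCO3, MeOH/H2O 9:1, 0 °C to rt
Reagents that add atoms: methanol, CO
Why: Direct oxidation of an aldehyde to its methyl ester through the hemiacetal (bromine in buffered aqueous methanol), mild conditions under which the secondary alcohol, the dialkyl peroxide and the ketal should survive; no stereocentre is touched.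

Step 5
Reactants: 6 methyl (3R)-3-[(3R)-3,5-dimethyl-5-(2,2,2-trifluoroethoxy)-1,2-dioxolan-3-yl]-3-hydroxypropanoate
Product: 9 (3S,4S)-cis-fused 1,2-dioxane/γ-lactone bearing CH3 plus OCH2CF3 at C6, via C3 triflate 7 (not isolated), via bicyclic peroxonium triflate 8 (not isolated)
Conditions: Tf2O (1.2 equiv), 2,6-di-tert-butyl-4-methylpyridine (2.5 equiv), CH2Cl2, −78 to 0 °C; aq. NaHCO3
Reagents that add atoms: none
Why: Proposed new method: O-triflation of the C3 carbinol sets up anchimeric displacement by the dioxolane oxygen Ob on C4 (3-exo-tet, inversion at C3) to give peroxonium ion 8, whose tertiary C4–Ob bond is opened from the rear by the ester carbonyl oxygen (5-endo-tet opening of the three-membered ring, as in acid lactonisation of β,γ-epoxy esters, inversion at C4), and triflate then removes the O-methyl group of the dialkoxycarbenium ion. The net event is a 1,2-shift of Ob from C4 to C3, so the 1,2-dioxolane takes up C3 and becomes the 1,2-dioxane while the γ-lactone closes in the same operation. The closest known reaction types are the rearrangement–ring expansion of 2-(1-sulfonyloxyalkyl) cyclic ethers through bicyclic oxonium ions (tetrahydrofuran to tetrahydropyran), the Lewis-acid dyotropic β-lactone to γ-lactone rearrangement, and the silver-assisted solvolysis of β-halo dialkyl peroxides through peroxonium ions; a dioxolane-to-dioxane shift with lactone capture has not been described. Both stereocentres derive stereospecifically from the Shi epoxide: C3 suffers one inversion and C4 two (steps 3 and 5), which equals anti addition of Ob and the acyloxy oxygen across the former Z-olefin and can only give the cis ring fusion with (3S,4S). The step needs oxygen participation to beat E1cB loss of triflate toward C2, a methyl or C5 shift to C3, and heterolysis of the O–O bond. A hindered non-nucleophilic base at low temperature, the cation-stabilising tertiary C4 terminus, the five-atom reach of the ester and the electron-poor trifluoroethyl ketal at C6 (no five-ring ether participation, poor Criegee-type migration) are meant to secure this.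

Step 6
Reactants: 9 (3S,4S)-cis-fused 1,2-dioxane/γ-lactone bearing CH3 plus OCH2CF3 at C6
Product: 10 (3S,4S,6R)-6-allyl-4,6-dimethyl cis-fused 1,2-dioxane/γ-lactone
Conditions: allyltrimethylsilane (4 equiv), TMSOTf (0.3 equiv), CH2Cl2, −78 to −40 °C
Reagents that add atoms: allyltrimethylsilane, C=CC[Si](C)(C)C
Why: Lewis-acid substitution of a monoperoxy ketal by an allylsilane through a peroxycarbenium ion (Hosomi–Sakurai type): both C6 epimers of 9 converge on one cation whose half-chair with C4–CH3 pseudoequatorial and C4–O pseudoaxial is attacked axially at C6 on the face syn to the lactone oxygen, because the other chair-forming trajectory needs an axial C4–CH3 that clashes 1,3-diaxially with the nucleophile, and this gives (6R).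

Step 7
Reactants: 10 (3S,4S,6R)-6-allyl-4,6-dimethyl cis-fused 1,2-dioxane/γ-lactone; 11 1-pentadecene
Product: 12 (3S,4S,6R)-6-(hexadec-2-enyl)-4,6-dimethyl cis-fused 1,2-dioxane/γ-lactone
Conditions: Hoveyda–Grubbs II catalyst (5 mol %), 11 (4 equiv), CH2Cl2, 40 °C
Reagents that add atoms: none
Why: Olefin cross-metathesis of two terminal olefins, driven by excess 11 and loss of ethene; dialkyl peroxides and lactones are tolerated by ruthenium carbenes and the E/Z ratio is irrelevant for the next step.

Step 8
Reactants: 12 (3S,4S,6R)-6-(hexadec-2-enyl)-4,6-dimethyl cis-fused 1,2-dioxane/γ-lactone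
Product: 13 CNP0079571.1
Conditions: dipotassium azodicarboxylate (excess), AcOH, CH2Cl2/MeOH, 0 °C to rt
Reagents that add atoms: none
Why: Diimide reduction: concerted syn transfer of two hydrogens to the C=C bond leaves untouched the O–O bond, which would not survive catalytic hydrogenation, and all three stereocentres.

Compound list
1 | m-xylene (1,3-dimethylbenzene) | Cc1cccc(C)c1 | starting material
2 | 1,5-dimethylcyclohexa-1,4-diene | CC1=CCC=C(C)C1 | intermediate
3 | (1S,6R)-1,3-dimethyl-7-oxabicyclo[4.1.0]hept-3-ene (C4 S, C3 R in target numbering) | C[C@]12CC(C)=CC[C@H]1O2 | intermediate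
4 | 2-[(2R,3S)-3-[2-hydroperoxy-2-(2,2,2-trifluoroethoxy)propyl]-3-methyloxiran-2-yl]acetaldehyde | FC(F)(F)COC(C)(OO)C[C@]1(C)O[C@@H]1CC=O | intermediate
5 | (3R)-3-[(3R)-3,5-dimethyl-5-(2,2,2-trifluoroethoxy)-1,2-dioxolan-3-yl]-3-hydroxypropanal | FC(F)(F)COC1(C)C[C@@](C)(OO1)[C@H](O)CC=O | intermediate
6 | methyl (3R)-3-[(3R)-3,5-dimethyl-5-(2,2,2-trifluoroethoxy)-1,2-dioxolan-3-yl]-3-hydroxypropanoate | FC(F)(F)COC1(C)C[C@@](C)(OO1)[C@H](O)CC(=O)OC | intermediate
7 | methyl (3R)-3-[(3R)-3,5-dimethyl-5-(2,2,2-trifluoroethoxy)-1,2-dioxolan-3-yl]-3-(trifluoromethylsulfonyloxy)propanoate | FC(F)(F)COC1(C)C[C@@](C)(OO1)[C@H](OS(=O)(=O)C(F)(F)F)CC(=O)OC | intermediate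
8 | bicyclic peroxonium triflate (Ob bridges C3 and C4 as a three-membered ring fused to the dioxolane, CH2CO2CH3 on C3 endo) | FC(F)(F)COC1(C)C[C@]2(C)[C@H](CC(=O)OC)[O+]2O1.[O-]S(=O)(=O)C(F)(F)F | intermediate
9 | (4aS,7aS)-3,4a-dimethyl-3-(2,2,2-trifluoroethoxy)tetrahydrofuro[3,2-c][1,2]dioxin-6-one (cis-fused dioxane/γ-lactone, 3S,4S in target numbering) | FC(F)(F)COC1(C)C[C@]2(C)OC(=O)C[C@@H]2OO1 | intermediate
10 | (3R,4aS,7aS)-3-allyl-3,4a-dimethyltetrahydrofuro[3,2-c][1,2]dioxin-6-one | C=CC[C@]1(C)C[C@]2(C)OC(=O)C[C@@H]2OO1 | intermediate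
11 | 1-pentadecene | CCCCCCCCCCCCCC=C | starting material
12 | (3R,4aS,7aS)-3-[(E)-hexadec-2-enyl]-3,4a-dimethyltetrahydrofuro[3,2-c][1,2]dioxin-6-one (E drawn, Z equally useful) | CCCCCCCCCCCCC/C=C/C[C@]1(C)C[C@]2(C)OC(=O)C[C@@H]2OO1 | intermediate
13 | CNP0079571.1, (3R,4aS,7aS)-3-hexadecyl-3,4a-dimethyltetrahydrofuro[3,2-c][1,2]dioxin-6-one (3S,4S,6R in target numbering) | CCCCCCCCCCCCCCCC[C@]1(C)C[C@]2(C)OC(=O)C[C@@H]2OO1 | target

Total step count: 8. Longest linear sequence: 8 (1 to 13).

Steps most likely to fail

Step 5. The triflate may lose triflic acid toward C2. A methyl or C5 shift to C3 may outrun participation by Ob. The peroxonium ion may also collapse by heterolysis of the O–O bond.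

The fallback uses known chemistry and closes the six-membered peroxide directly.
- It sets out from 2, which is epoxidised with the enantiomeric (L-series) Shi ketone to the enantiomeric epoxide F1.
- Ozonolysis in CH2Cl2 with Me2S work-up gives the epoxy keto aldehyde F2, and Pinnick oxidation gives the epoxy keto acid F3.
- Catalytic camphorsulfonic acid closes the carboxyl group onto the tertiary C4 with inversion, which now gives the correct (4S) centre in the β-hydroxy-γ-lactone F4.
- MsCl/Et3N gives the mesylate F5, and DBU eliminates it to the butenolide F6.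
- Urea–H2O2 with catalytic acid in CF3CH2OH turns the ketone into the hydroperoxy ketal F7.
- Catalytic Et2NH triggers the intramolecular oxa-Michael addition (6-exo-trig, cis fusion enforced by C4), which comes back to the route at 9.

Step 3. The primary ozonide may cleave in the wrong sense and put the carbonyl oxide on C1. The carbonyl oxide may be captured by the tethered aldehyde. The epoxide may be solvolysed before the hydroperoxide closes.

The fallback takes the peroxide from H2O2 instead of ozone.
- It sets out from 3, and ozonolysis with Me2S work-up gives the epoxy keto aldehyde F8.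
- Bromine/NaHCO3 in aqueous methanol gives the epoxy keto ester F9.
- Urea–H2O2 in CF3CH2OH with catalytic phosphomolybdic acid forms the hydroperoxy ketal F10 at the only ketone.
- F10 closes 5-exo on C4 under the same conditions and comes back to the route at 6.

Step 6. Facial selectivity may erode if a twist or the alternative half-chair reacts. The peroxycarbenium ion may fragment before the silane arrives.

The fallback delivers the whole chain as a slim sp2 nucleophile and drops the metathesis.
- It sets out from 9, which is treated with potassium (E)-hexadec-1-enyltrifluoroborate and BF3·OEt2 to give the 6-alkenyl dioxane lactone F11.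
- Diimide reduction under the conditions of step 8 then comes back to the route at 13.

Further compounds
F1 | step 5 | (1R,6S)-1,3-dimethyl-7-oxabicyclo[4.1.0]hept-3-ene | C[C@@]12CC(C)=CC[C@@H]1O2
F2 | step 5 | 2-[(2S,3R)-3-methyl-3-(2-oxopropyl)oxiran-2-yl]acetaldehyde | CC(=O)C[C@@]1(C)O[C@H]1CC=O
F3 | step 5 | 2-[(2S,3R)-3-methyl-3-(2-oxopropyl)oxiran-2-yl]acetic acid | CC(=O)C[C@@]1(C)O[C@H]1CC(=O)O
F4 | step 5 | (4S,5S)-4-hydroxy-5-methyl-5-(2-oxopropyl)oxolan-2-one | CC(=O)C[C@]1(C)OC(=O)C[C@@H]1O
F5 | step 5 | (2S,3S)-2-methyl-5-oxo-2-(2-oxopropyl)oxolan-3-yl methanesulfonate | CC(=O)C[C@]1(C)OC(=O)C[C@@H]1OS(C)(=O)=O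
F6 | step 5 | (5S)-5-methyl-5-(2-oxopropyl)furan-2(5H)-one | CC(=O)C[C@]1(C)OC(=O)C=C1
F7 | step 5 | (5S)-5-[2-hydroperoxy-2-(2,2,2-trifluoroethoxy)propyl]-5-methylfuran-2(5H)-one | FC(F)(F)COC(C)(OO)C[C@]1(C)OC(=O)C=C1
F8 | step 3 | 2-[(2R,3S)-3-methyl-3-(2-oxopropyl)oxiran-2-yl]acetaldehyde | CC(=O)C[C@]1(C)O[C@@H]1CC=O
F9 | step 3 | methyl 2-[(2R,3S)-3-methyl-3-(2-oxopropyl)oxiran-2-yl]acetate | CC(=O)C[C@]1(C)O[C@@H]1CC(=O)OC
F10 | step 3 | methyl 2-[(2R,3S)-3-[2-hydroperoxy-2-(2,2,2-trifluoroethoxy)propyl]-3-methyloxiran-2-yl]acetate | FC(F)(F)COC(C)(OO)C[C@]1(C)O[C@@H]1CC(=O)OC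
F11 | step 6 | 6-[(E)-hexadec-1-enyl] analogue of 13 (alkenyl group cis to the lactone oxygen) | CCCCCCCCCCCCCC/C=C/[C@]1(C)C[C@]2(C)OC(=O)C[C@@H]2OO1
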